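**Strategy.** Sideroxylonal A is dissected through its dihydropyran ring: cutting O1–C2 and C3–C4 in a retro-oxa-Diels–Alder sense reveals two tautomers of one C13 monomer. One is an ortho-quinone methide (C4a, C8a–O1, and C4 with its isobutyl group). The other is an (E)-ortho-hydroxystyrene (C2 with the second diformylphloroglucinol ring, C3 with its isopropyl group). The key step is a chiral Brønsted acid-catalysed tautomerising dimerisation of (E)-5-(3-methylbut-1-enyl)-2,4-diformylphloroglucinol: one molecule is protonated to the quinone methide and a second adds across it. The pyran ring, the C3–C4 bond and all three stereocentres arise in one operation. The monomer comes from phloroglucinol by formylation, bromination and Suzuki coupling.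

Key step: step 5

Assumption: the sense of induction of the chiral phosphoramide cannot be assigned in advance; the (R)-catalyst is written, and its (S)-enantiomer is used instead if the first run shows the antipode to be favoured.

Step 1
Reactants: 1 phloroglucinol (benzene-1,3,5-triol)
Product: 2 2,4,6-trihydroxybenzene-1,3-dicarbaldehyde (2,4-diformylphloroglucinol)
Conditions: POCl3 (2.2 equiv), DMF (2.2 equiv), 1,4-dioxane, 0 °C to rt; then H2O, rt
Reagents that add atoms: N,N-dimethylformamide (CN(C)C=O); water (O)
Why: Twofold Vilsmeier–Haack formylation, in which the chloroiminium ion from POCl3 and DMF should attack the highly activated ring twice (a third attack on the deactivated ring is slow) and hydrolysis of the bis-iminium salt should release the dialdehyde.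

Step 2
Reactants: 2 2,4,6-trihydroxybenzene-1,3-dicarbaldehyde
Product: 3 5-bromo-2,4,6-trihydroxybenzene-1,3-dicarbaldehyde
Conditions: NBS (1.0 equiv), MeCN, 0 °C, dark
Reagents that add atoms: N-bromosuccinimide (O=C1CCC(=O)N1Br)
Why: Electrophilic aromatic bromination, in which the single free ring position, ortho/para to all three hydroxyl groups, should react with one equivalent of NBS before any ipso attack at a formyl-bearing carbon.

Step 3
Reactants: 4 3-methylbut-1-yne
Product: 5 (E)-4,4,5,5-tetramethyl-2-(3-methylbut-1-en-1-yl)-1,3,2-dioxaborolane
Conditions: pinacolborane (1.05 equiv), Cp2Zr(H)Cl (5 mol%), CH2Cl2, rt, sealed vessel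
Reagents that add atoms: pinacolborane (CC1(C)OBOC1(C)C)
Why: Cp2Zr(H)Cl-catalysed hydroboration of a terminal alkyne (syn hydrozirconation, then zirconium-to-boron exchange) should give the anti-Markovnikov alkenylboronate, the syn addition fixing the E geometry.

Step 4
Reactants: 3 5-bromo-2,4,6-trihydroxybenzene-1,3-dicarbaldehyde; 5 (E)-4,4,5,5-tetramethyl-2-(3-methylbut-1-en-1-yl)-1,3,2-dioxaborolane
Product: 6 2,4,6-trihydroxy-5-[(E)-3-methylbut-1-en-1-yl]benzene-1,3-dicarbaldehyde
Conditions: Pd(OAc)2 (5 mol%), SPhos (2-dicyclohexylphosphino-2',6'-dimethoxybiphenyl, 10 mol%), K3PO4 (4 equiv), 1,4-dioxane/H2O, 70 °C; work-up with cold aqueous NaH2PO4 (pH 4–5)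
Reagents that add atoms: none
Why: Suzuki–Miyaura coupling, in which the electron-rich biaryl phosphine should let zerovalent palladium insert into the hindered C–Br bond and the alkenyl group is transferred with retention of the E geometry, the product staying a stable phenoxide until the mildly acidic work-up.

Step 5
Reactants: 6 2,4,6-trihydroxy-5-[(E)-3-methylbut-1-en-1-yl]benzene-1,3-dicarbaldehyde (two molecules)
Product: 8 sideroxylonal A, via ortho-quinone methide 7 (not isolated)
Conditions: (R)-N-triflylphosphoramide of 3,3'-bis(2,4,6-triisopropylphenyl)-1,1'-bi-2-naphthol (10 mol%), 5 Å molecular sieves, toluene/CH2Cl2, −20 °C to rt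
Reagents that add atoms: none
Why: Proposed new method: the bifunctional chiral acid should shuttle a proton from an ortho-hydroxyl to the alkene carbon remote from the ring in one molecule of 6, giving the ortho-quinone methide 7 as a hydrogen-bonded chiral ion pair, and a second molecule of 6, held to the same phosphoramide anion through an ortho-hydroxyl, should add with its isopropyl-bearing carbon to the exocyclic carbon of 7 (C3–C4 bond) before the quinone methide oxygen closes onto the aryl-stabilised benzylic carbon (O1–C2 bond). The closest known reaction types are the chiral phosphoric acid-catalysed inverse-electron-demand oxa-Diels–Alder reaction of in situ generated ortho-quinone methides with ortho-hydroxystyrenes and the acid-induced racemic dimerisation of 2-vinylphenols to 2-arylchromans; new here are the enantioselective homodimerisation and the formyl-rich, alkyl-substituted quinone methide. The dihydropyran ring closes in an asynchronous [4+2] mode in which the C3–C4 bond leads and the O1–C2 bond follows as a six-membered closure of the oxygen onto a cation-like benzylic carbon. C2 and C3 should come out trans because the E geometry of the dienophile is transferred suprafacially; C3 and C4 should come out cis because the twisted, doubly ortho-substituted aryl group is expected to sit exo and leave the isopropyl group endo to the (E)-quinone methide, an arrangement that leads to the half-chair with C2-aryl and C3-isopropyl equatorial and C4-isobutyl pseudo-axial, free of peri strain with the C5 hydroxyl; the absolute configuration (2R,3R,4S) is set by the chiral anion, which shields one face of the ion-paired quinone methide. The step needs head-to-tail regioselectivity, which the opposite polarity of the two tautomers secures, and exo-aryl and enantiofacial selectivity over a racemic background, which low temperature, the absence of any other acid and the confined strong acid are meant to secure; the product has neither an alkene nor a free aromatic position and cannot react further.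

**Compound list**

1 | phloroglucinol (benzene-1,3,5-triol) | Oc1cc(O)cc(O)c1 | starting material
2 | 2,4,6-trihydroxybenzene-1,3-dicarbaldehyde | O=Cc1c(O)cc(O)c(C=O)c1O | intermediate
3 | 5-bromo-2,4,6-trihydroxybenzene-1,3-dicarbaldehyde | O=Cc1c(O)c(Br)c(O)c(C=O)c1O | intermediate
4 | 3-methylbut-1-yne | CC(C)C#C | starting material
5 | (E)-4,4,5,5-tetramethyl-2-(3-methylbut-1-en-1-yl)-1,3,2-dioxaborolane | CC(C)/C=C/B1OC(C)(C)C(C)(C)O1 | intermediate
6 | 2,4,6-trihydroxy-5-[(E)-3-methylbut-1-en-1-yl]benzene-1,3-dicarbaldehyde | CC(C)/C=C/c1c(O)c(C=O)c(O)c(C=O)c1O | intermediate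
7 | (E)-2,4-dihydroxy-5-(3-methylbutylidene)-6-oxocyclohexa-1,3-diene-1,3-dicarbaldehyde (ortho-quinone methide tautomer of 6, not isolated) | CC(C)C/C=C1/C(=O)C(C=O)=C(O)C(C=O)=C1O | intermediate
8 | sideroxylonal A, (2R,3R,4S)-2-(3,5-diformyl-2,4,6-trihydroxyphenyl)-5,7-dihydroxy-4-(2-methylpropyl)-3-(propan-2-yl)-3,4-dihydro-2H-chromene-6,8-dicarbaldehyde | CC(C)C[C@@H]1c2c(O)c(C=O)c(O)c(C=O)c2O[C@@H](c2c(O)c(C=O)c(O)c(C=O)c2O)[C@@H]1C(C)C | target

**Step count and risks**

Total step count: 5. Longest linear sequence: 4 steps (1 → 2 → 3 → 6 → 8).

Steps most likely to fail: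

1. Step 5. The chiral counter-anion may discriminate the two faces of the quinone methide poorly, an uncatalysed racemic dimerisation may compete, and the approach with the aryl group endo may lead to the C4-epimeric series. Fallback with known chemistry, setting out from 6: the dimerisation is run without chiral information (diphenyl phosphate, 10 mol%, toluene, rt, or heating in toluene). This is the known acid- or heat-induced head-to-tail oxa-Diels–Alder dimerisation of ortho-hydroxystyrenes through their ortho-quinone methide tautomers. It should give racemic sideroxylonal A, that is 8 together with its mirror image ent-sideroxylonal A F1. C4 epimers are removed on silica, and the racemate is resolved by preparative HPLC on a chiral stationary phase (amylose tris(3,5-dimethylphenylcarbamate)). The route is rejoined at 8.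

2. Step 4. Oxidative addition into the electron-rich, doubly ortho-substituted polyphenoxide may be slow and the salicylaldehyde-type sites may sequester the catalyst, so that protodebromination outruns coupling. Fallback, setting out from 3: peracetylation (Ac2O, pyridine, DMAP cat., CH2Cl2, 0 °C) should give 2-bromo-4,6-diformylbenzene-1,3,5-triyl triacetate F2, an electron-poor, non-chelating aryl bromide. Anhydrous Suzuki–Miyaura coupling with 5 (Pd(OAc)2, SPhos, CsF, THF, 60 °C) should give (E)-2,4-diformyl-6-(3-methylbut-1-en-1-yl)benzene-1,3,5-triyl triacetate F3. Methanolysis (K2CO3, MeOH, 0 °C, then cold aqueous NaH2PO4) returns the route to 6.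

3. Step 2. The electrophile may attack ipso at a formyl-bearing carbon (bromodeformylation) or oxidise the electron-rich ring instead of brominating cleanly once. Fallback, setting out from 1: the halogen is introduced before the formyl groups. Mono-iodination (I2, NaHCO3, THF/H2O, 0 °C) should give 2-iodobenzene-1,3,5-triol F4. Twofold Vilsmeier–Haack formylation (POCl3, DMF, EtOAc, 0 °C to rt, then H2O) should give 2,4,6-trihydroxy-5-iodobenzene-1,3-dicarbaldehyde F5. F5 is coupled with 5 under the conditions of step 4, and the route is rejoined at 6.

Further compounds
F1 | step 5 | ent-sideroxylonal A, (2S,3S,4R)-2-(3,5-diformyl-2,4,6-trihydroxyphenyl)-5,7-dihydroxy-4-(2-methylpropyl)-3-(propan-2-yl)-3,4-dihydro-2H-chromene-6,8-dicarbaldehyde | CC(C)C[C@H]1c2c(O)c(C=O)c(O)c(C=O)c2O[C@H](c2c(O)c(C=O)c(O)c(C=O)c2O)[C@H]1C(C)C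
F2 | step 4 | 2-bromo-4,6-diformylbenzene-1,3,5-triyl triacetate | CC(=O)Oc1c(Br)c(OC(C)=O)c(C=O)c(OC(C)=O)c1C=O
F3 | step 4 | (E)-2,4-diformyl-6-(3-methylbut-1-en-1-yl)benzene-1,3,5-triyl triacetate | CC(C)/C=C/c1c(OC(C)=O)c(C=O)c(OC(C)=O)c(C=O)c1OC(C)=O
F4 | step 2 | 2-iodobenzene-1,3,5-triol | Oc1cc(O)c(I)c(O)c1
F5 | step 2 | 2,4,6-trihydroxy-5-iodobenzene-1,3-dicarbaldehyde | O=Cc1c(O)c(I)c(O)c(C=O)c1O
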